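**Retrosynthetic overview** (isoflavan numbering; ring A = formyl arene, ring C = pyran, ring B = prenylated aryl)
1. Ring C is closed last by O1–C2 bond formation (Mitsunobu reaction of the C8a phenol with the C2 alcohol); the formyl group travels as a dimethyl acetal and the ring B phenol as its diethylcarbamate.
2. Ring A (C4a, C5, C6, C7, C8, C8a) is a pentasubstituted phloroglucinol in which C6 and C8 each lie between two oxygens, so formylation of a finished ring could not be directed. The ring is instead assembled around the formyl carbon: C8–C8a, C6–C7 and C4a–C8a are formed from 3-methoxy-4-alkylcyclobutenone 21 and acetal-bearing siloxyalkyne 25.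
3. Cyclobutenone 21 is disconnected by a ketene/methoxyacetylene (2+2) cycloaddition to acid 15, whose C4a and C8a carbons are added to bromide 12 by malonate alkylation.
4. The C3 stereocentre comes from catalytic enantioselective bromide opening of 3-aryloxetane 9; ring B is elaborated from 3-methoxyphenol by two carbamate-directed lithiations (prenyl, then boron) and nickel-catalysed coupling with 3-iodooxetane.
5. Order of rings: ring B (present from the start), ring A (step 12), ring C (step 14).

Key step: step 12

Remarks: Ar stands for 2-(diethylcarbamoyloxy)-4-methoxy-3-(3-methylbut-2-en-1-yl)phenyl (ring B with its carbamate). The sense of induction in step 5 is not assumed; the antipode of the catalyst that leads to (R)-11 is the one used. Compound 21 is carried as a mixture of epimers at its ring sp3 carbon, which becomes aromatic C4a.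

**Step 1**
Reactants: 1 3-methoxyphenol
Product: 2 3-methoxyphenyl N,N-diethylcarbamate
Conditions: ClC(O)NEt2, K2CO3, MeCN, reflux
Reagents that add atoms: diethylcarbamoyl chloride, CCN(CC)C(Cl)=O
Why: O-acylation of the phenoxide with the carbamoyl chloride gives the aryl O-carbamate, which directs both ring B lithiations and masks the ring B phenol until the last step.

**Step 2**
Reactants: 2 3-methoxyphenyl N,N-diethylcarbamate
Product: 4 3-methoxy-2-(3-methylbut-2-en-1-yl)phenyl N,N-diethylcarbamate, via aryllithium 3 (not isolated)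
Conditions: s-BuLi, TMEDA, THF, −78 °C; CuBr·SMe2 (10 mol %), prenyl bromide, −78 to −30 °C
Reagents that add atoms: prenyl bromide (1-bromo-3-methylbut-2-ene), CC(C)=CCBr
Why: Directed ortho-metalation occurs at C2, the position activated by both the carbamate and the methoxy group, and copper-catalysed allylic substitution at the primary carbon of prenyl bromide follows, the low temperature preventing the anionic ortho-Fries shift of the carbamoyl group.

**Step 3**
Reactants: 4 3-methoxy-2-(3-methylbut-2-en-1-yl)phenyl N,N-diethylcarbamate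
Product: 7 [2-(diethylcarbamoyloxy)-4-methoxy-3-(3-methylbut-2-en-1-yl)phenyl]boronic acid, via aryllithium 5 (not isolated), via lithium aryltrimethoxyborate 6 (not isolated)
Conditions: s-BuLi, TMEDA, THF, −78 °C; B(OMe)3, −78 °C to rt; aq. HCl to pH 5
Reagents that add atoms: trimethyl borate, COB(OC)OC; water, O
Why: In this second directed ortho-metalation the carbamate delivers the base to its only free ortho position (pre-complexation should make ring deprotonation faster than removal of the benzylic–allylic prenyl protons at −78 °C), and borylation of the aryllithium with mild hydrolysis gives the boronic acid.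

**Step 4**
Reactants: 7 [2-(diethylcarbamoyloxy)-4-methoxy-3-(3-methylbut-2-en-1-yl)phenyl]boronic acid; 8 3-iodooxetane
Product: 9 3-Ar-oxetane
Conditions: NiI2 (6 mol %), trans-2-aminocyclohexanol hydrochloride (6 mol %), NaHMDS, i-PrOH, 80 °C
Reagents that add atoms: none
Why: Nickel-catalysed Suzuki–Miyaura coupling of a secondary alkyl iodide with an arylboronic acid (amino alcohol ligand, alkoxide base) is the standard way to attach an oxetan-3-yl group to an arene, and the aryl carbamate C–O bond should not be activated by this phosphine-free nickel system at 80 °C.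

**Step 5**
Reactants: 9 3-Ar-oxetane
Product: 11 (2R)-2-Ar-3-bromopropan-1-ol, via trimethylsilyl ether 10 (not isolated)
Conditions: TMSBr, chiral arylpyrrolidine squaramide (5 mol %), t-BuOMe, −78 °C; Et3N, MeOH; then citric acid, MeOH, 0 °C
Reagents that add atoms: bromotrimethylsilane, C[Si](C)(C)Br
Why: This is an enantioselective desymmetrisation of a 3-substituted oxetane by hydrogen-bond-donor catalysis, in which the squaramide-bound bromide opens the silylated oxetane by SN2 attack at one of its two enantiotopic CH2 groups and so sets C3 as (R) under catalyst control, after which methanolysis removes the labile trimethylsilyl ether.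

**Step 6**
Reactants: 11 (2R)-2-Ar-3-bromopropan-1-ol
Product: 12 [(2R)-2-Ar-3-bromopropoxy](tert-butyl)dimethylsilane
Conditions: TBSCl, imidazole, CH2Cl2, 0 °C to rt
Reagents that add atoms: tert-butyldimethylsilyl chloride, CC(C)(C)[Si](C)(C)Cl
Why: Imidazole-mediated silylation of the primary alcohol installs a silyl ether that survives malonate alkylation, hydroxide and heat, and imidazole is too weak a base to close the bromohydrin back to the oxetane.

**Step 7**
Reactants: 12 [(2R)-2-Ar-3-bromopropoxy](tert-butyl)dimethylsilane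
Product: 13 dimethyl 2-[(2R)-2-Ar-3-(tert-butyldimethylsilyloxy)propyl]propanedioate
Conditions: CH2(CO2Me)2, NaH, NaI (cat.), DMF, 60 °C
Reagents that add atoms: dimethyl malonate, COC(=O)CC(=O)OC
Why: Malonic ester alkylation (SN2 with iodide catalysis) at the primary carbon adds the future C4a and C8a carbons, the soft and weakly basic malonate anion limiting E2 loss of the benzylic hydrogen, and the stereocentre is not a reacting centre.

**Step 8**
Reactants: 13 dimethyl 2-[(2R)-2-Ar-3-(tert-butyldimethylsilyloxy)propyl]propanedioate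
Product: 15 (4R)-4-Ar-5-(tert-butyldimethylsilyloxy)pentanoic acid, via malonic acid 14 (not isolated)
Conditions: LiOH, THF/MeOH/H2O, 40 °C; cold 1 M HCl to pH 3–4; pyridine, 110 °C
Reagents that add atoms: lithium hydroxide, [Li+].[OH-]
Why: Saponification and thermal decarboxylation of the alkylmalonic acid (malonic ester synthesis) give the acid, since hydroxide at 40 °C should leave the hindered aryl diethylcarbamate and the primary silyl ether intact and pyridine buffers the decarboxylation.

**Step 9**
Reactants: 16 chloroacetaldehyde dimethyl acetal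
Product: 18 methoxyacetylene, via sodium methoxyethynide 17 (not isolated)
Conditions: NaNH2 (3 equiv), liquid NH3, −33 °C; cold brine, −20 °C; distilled into CH2Cl2 at −78 °C
Reagents that add atoms: none
Why: Two amide-induced beta-eliminations (methanol, then HCl) and deprotonation give the sodium acetylide, which water protonates, the standard preparation of alkoxyacetylenes from chloroacetaldehyde acetals.

**Step 10**
Reactants: 15 (4R)-4-Ar-5-(tert-butyldimethylsilyloxy)pentanoic acid; 18 methoxyacetylene
Product: 21 4-[(2R)-2-Ar-3-(tert-butyldimethylsilyloxy)propyl]-3-methoxycyclobut-2-en-1-one (both C4 epimers), via acid chloride 19 (not isolated), via ketene 20 (not isolated)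
Conditions: 1-chloro-N,N,2-trimethylprop-1-en-1-amine (1.0 equiv), CH2Cl2, 0 °C to rt; then slow addition to 18 (5 equiv), Et3N, CH2Cl2, 0 °C to rt
Reagents that add atoms: none
Why: The alpha-chloroenamine gives the acid chloride without HCl (sparing the silyl ether and the prenyl alkene), Et3N dehydrochlorinates it to the aldoketene, and the ketene–alkoxyalkyne (2+2) cycloaddition joins the ketene carbonyl carbon to the nucleophilic terminal alkyne carbon to give the 3-methoxy-4-alkyl regioisomer, the new ring stereocentre being uncontrolled and irrelevant and slow addition into excess 18 holding back ketene dimerisation.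

**Step 11**
Reactants: 22 methyl dimethoxyacetate
Product: 25 3,3-dimethoxy-1-(triisopropylsilyloxy)prop-1-yne, via dibromoenolate 23 (not isolated), via ynolate 24 (not isolated)
Conditions: CH2Br2, LiTMP, THF, −78 °C; 22; n-BuLi, −78 °C to rt; TIPSCl, −78 to 0 °C
Reagents that add atoms: dibromomethane, BrCBr; triisopropylsilyl chloride, CC(C)[Si](Cl)(C(C)C)C(C)C
Why: In this Kowalski ester homologation dibromomethyllithium adds to the ester, the dibromoketone enolate undergoes bromine–lithium exchange and a carbenoid 1,2-shift to the ynolate, and the bulky silyl chloride silylates on oxygen to give the siloxyalkyne.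

**Step 12**
Reactants: 21 4-[(2R)-2-Ar-3-(tert-butyldimethylsilyloxy)propyl]-3-methoxycyclobut-2-en-1-one; 25 3,3-dimethoxy-1-(triisopropylsilyloxy)prop-1-yne
Product: 30 2-[(2R)-2-Ar-3-(tert-butyldimethylsilyloxy)propyl]-6-(dimethoxymethyl)-3-methoxy-5-(triisopropylsilyloxy)phenol, via vinylketene 26 (not isolated), via vinylcyclobutenone 27 (not isolated), via dienylketene 28 (not isolated), via cyclohexadienone 29 (not isolated)
Conditions: 25 (1.5 equiv), toluene, 80 °C then 110 °C, sealed tube, argon
Reagents that add atoms: none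
Why: Heat opens 21 by a conrotatory four-electron electrocyclic reaction to vinylketene 26, and the polarised ynol ether 25 adds to it in a ketene–alkyne (2+2) cycloaddition in which the acetal-bearing carbon (remote from oxygen, nucleophilic) bonds to the ketene carbonyl carbon (C8–C8a) and the oxygen-bearing carbon to the ketene alpha-carbon (C6–C7), giving vinylcyclobutenone 27. Release of the ring strain of 27 drives a second four-electron opening to dienylketene 28, and ring A is closed by its disrotatory six-electron electrocyclisation (C4a–C8a) to cyclohexadienone 29, which tautomerises to phenol 30. The closest known reaction is the Danheiser benzannulation of cyclobutenones, 3-siloxycyclobutenones included, with triisopropylsiloxyalkynes; the acetal substituent on the alkyne is the untested variable. No stereocentre is formed: the ring sp3 carbon of 21 becomes aromatic C4a, so both epimers converge, and C3 is never a reacting centre. The only selectivity needed is the orientation of the (2+2) step, which the oxygen donor of 25 secures; with it, connectivity alone places CH(OMe)2 on C8, OSi on C7, H on C6, OMe on C5 and the chain on C4a and leaves the C8a hydroxyl as the single free phenol. An excess of 25 is used so that ketene capture outruns dimerisation of 26 and acylation of 30.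

**Step 13**
Reactants: 30 2-[(2R)-2-Ar-3-(tert-butyldimethylsilyloxy)propyl]-6-(dimethoxymethyl)-3-methoxy-5-(triisopropylsilyloxy)phenol
Product: 31 4-[(2R)-2-Ar-3-hydroxypropyl]-2-(dimethoxymethyl)-5-methoxybenzene-1,3-diol
Conditions: TBAF (3 equiv), THF, 0 °C to rt; pH 7 phosphate buffer
Reagents that add atoms: none
Why: Fluoride-mediated desilylation cleaves the aryl triisopropylsilyl ether and the primary tert-butyldimethylsilyl ether, while acetal, carbamate and C3 are inert to fluoride and the neutral work-up spares the acid-labile acetal.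

**Step 14**
Reactants: 31 4-[(2R)-2-Ar-3-hydroxypropyl]-2-(dimethoxymethyl)-5-methoxybenzene-1,3-diol
Product: 32 (3R)-3-Ar-8-(dimethoxymethyl)-5-methoxychroman-7-ol
Conditions: PPh3, DIAD, THF (0.01 M), 0 °C to rt, slow addition of 31 to the pre-formed betaine
Reagents that add atoms: none
Why: In this intramolecular Mitsunobu etherification the C8a phenoxide displaces the oxyphosphonium group at primary C2 in a 6-exo-tet closure of ring C, the C7 phenol can react only between molecules and is outrun at high dilution, the ring B oxygen is masked, and C3 is untouched because substitution takes place at C2.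

**Step 15**
Reactants: 32 (3R)-3-Ar-8-(dimethoxymethyl)-5-methoxychroman-7-ol
Product: 34 (3R)-7-hydroxy-3-[2-hydroxy-4-methoxy-3-(3-methylbut-2-en-1-yl)phenyl]-5-methoxychroman-8-carbaldehyde, via acetal diphenol 33 (not isolated)
Conditions: LiAlH4, THF, 0 °C to rt; then 1 M HCl, THF/H2O, 0 °C
Reagents that add atoms: water, O
Why: Hydride attack at the carbamate carbonyl expels the ring B phenoxide (reductive cleavage of an aryl carbamate) while the acetal shields the formyl carbon, and the aqueous acid of the work-up then hydrolyses the very electron-rich aryl acetal to the aldehyde under conditions too mild for cyclisation of the prenyl group onto the neighbouring phenol.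

**Compound list**
1 | 3-methoxyphenol | COc1cccc(O)c1 | starting material
2 | 3-methoxyphenyl N,N-diethylcarbamate | CCN(CC)C(=O)Oc1cccc(OC)c1 | intermediate
3 | 2-lithio-3-methoxyphenyl N,N-diethylcarbamate (aryllithium, formed in situ) | CCN(CC)C(=O)Oc1cccc(OC)c1[Li] | intermediate
4 | 3-methoxy-2-(3-methylbut-2-en-1-yl)phenyl N,N-diethylcarbamate | CCN(CC)C(=O)Oc1cccc(OC)c1CC=C(C)C | intermediate
5 | 6-lithio-3-methoxy-2-(3-methylbut-2-en-1-yl)phenyl N,N-diethylcarbamate (aryllithium, formed in situ) | CCN(CC)C(=O)Oc1c([Li])ccc(OC)c1CC=C(C)C | intermediate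
6 | lithium trimethoxy(Ar)borate (formed in situ) | [Li+].CO[B-](OC)(OC)c1ccc(OC)c(CC=C(C)C)c1OC(=O)N(CC)CC | intermediate
7 | [2-(diethylcarbamoyloxy)-4-methoxy-3-(3-methylbut-2-en-1-yl)phenyl]boronic acid | OB(O)c1ccc(OC)c(CC=C(C)C)c1OC(=O)N(CC)CC | intermediate
8 | 3-iodooxetane | IC1COC1 | starting material
9 | 3-Ar-oxetane (3-methoxy-2-(3-methylbut-2-en-1-yl)-6-(oxetan-3-yl)phenyl N,N-diethylcarbamate) | CCN(CC)C(=O)Oc1c(C2COC2)ccc(OC)c1CC=C(C)C | intermediate
10 | [(2R)-2-Ar-3-bromopropoxy]trimethylsilane (formed in situ) | COc1ccc([C@@H](CBr)CO[Si](C)(C)C)c(OC(=O)N(CC)CC)c1CC=C(C)C | intermediate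
11 | (2R)-2-Ar-3-bromopropan-1-ol | COc1ccc([C@@H](CBr)CO)c(OC(=O)N(CC)CC)c1CC=C(C)C | intermediate
12 | [(2R)-2-Ar-3-bromopropoxy](tert-butyl)dimethylsilane | COc1ccc([C@@H](CBr)CO[Si](C)(C)C(C)(C)C)c(OC(=O)N(CC)CC)c1CC=C(C)C | intermediate
13 | dimethyl 2-[(2R)-2-Ar-3-(tert-butyldimethylsilyloxy)propyl]propanedioate | COc1ccc([C@@H](CC(C(=O)OC)C(=O)OC)CO[Si](C)(C)C(C)(C)C)c(OC(=O)N(CC)CC)c1CC=C(C)C | intermediate
14 | 2-[(2R)-2-Ar-3-(tert-butyldimethylsilyloxy)propyl]propanedioic acid (not purified) | COc1ccc([C@@H](CC(C(=O)O)C(=O)O)CO[Si](C)(C)C(C)(C)C)c(OC(=O)N(CC)CC)c1CC=C(C)C | intermediate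
15 | (4R)-4-Ar-5-(tert-butyldimethylsilyloxy)pentanoic acid | COc1ccc([C@@H](CCC(=O)O)CO[Si](C)(C)C(C)(C)C)c(OC(=O)N(CC)CC)c1CC=C(C)C | intermediate
16 | chloroacetaldehyde dimethyl acetal (2-chloro-1,1-dimethoxyethane) | COC(CCl)OC | starting material
17 | sodium methoxyethynide (formed in situ) | [Na+].[C-]#COC | intermediate
18 | methoxyacetylene | COC#C | intermediate
19 | (4R)-4-Ar-5-(tert-butyldimethylsilyloxy)pentanoyl chloride (formed in situ) | COc1ccc([C@@H](CCC(=O)Cl)CO[Si](C)(C)C(C)(C)C)c(OC(=O)N(CC)CC)c1CC=C(C)C | intermediate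
20 | (4R)-4-Ar-5-(tert-butyldimethylsilyloxy)pent-1-en-1-one (ketene, formed in situ) | COc1ccc([C@@H](CC=C=O)CO[Si](C)(C)C(C)(C)C)c(OC(=O)N(CC)CC)c1CC=C(C)C | intermediate
21 | 4-[(2R)-2-Ar-3-(tert-butyldimethylsilyloxy)propyl]-3-methoxycyclobut-2-en-1-one, both epimers at C4 | COc1ccc([C@@H](CC2C(=O)C=C2OC)CO[Si](C)(C)C(C)(C)C)c(OC(=O)N(CC)CC)c1CC=C(C)C | intermediate
22 | methyl dimethoxyacetate | COC(OC)C(=O)OC | starting material
23 | lithium 1,1-dibromo-3,3-dimethoxyprop-1-en-2-olate (formed in situ) | [Li+].[O-]C(=C(Br)Br)C(OC)OC | intermediate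
24 | lithium 3,3-dimethoxyprop-1-yn-1-olate (ynolate, formed in situ) | [Li+].[O-]C#CC(OC)OC | intermediate
25 | 3,3-dimethoxy-1-(triisopropylsilyloxy)prop-1-yne | COC(OC)C#CO[Si](C(C)C)(C(C)C)C(C)C | intermediate
26 | (6R)-6-Ar-7-(tert-butyldimethylsilyloxy)-3-methoxyhepta-1,3-dien-1-one (vinylketene, formed in situ) | COc1ccc([C@@H](CC=C(OC)C=C=O)CO[Si](C)(C)C(C)(C)C)c(OC(=O)N(CC)CC)c1CC=C(C)C | intermediate
27 | 4-[(4R)-4-Ar-5-(tert-butyldimethylsilyloxy)-1-methoxypent-1-en-1-yl]-2-(dimethoxymethyl)-3-(triisopropylsilyloxy)cyclobut-2-en-1-one (formed in situ) | COc1ccc([C@@H](CC=C(OC)C2C(=O)C(C(OC)OC)=C2O[Si](C(C)C)(C(C)C)C(C)C)CO[Si](C)(C)C(C)(C)C)c(OC(=O)N(CC)CC)c1CC=C(C)C | intermediate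
28 | (8R)-8-Ar-9-(tert-butyldimethylsilyloxy)-2-(dimethoxymethyl)-5-methoxy-3-(triisopropylsilyloxy)nona-1,3,5-trien-1-one (dienylketene, formed in situ) | COc1ccc([C@@H](CC=C(OC)C=C(O[Si](C(C)C)(C(C)C)C(C)C)C(=C=O)C(OC)OC)CO[Si](C)(C)C(C)(C)C)c(OC(=O)N(CC)CC)c1CC=C(C)C | intermediate
29 | 6-[(2R)-2-Ar-3-(tert-butyldimethylsilyloxy)propyl]-2-(dimethoxymethyl)-5-methoxy-3-(triisopropylsilyloxy)cyclohexa-2,4-dien-1-one (formed in situ) | COc1ccc([C@@H](CC2C(=O)C(C(OC)OC)=C(O[Si](C(C)C)(C(C)C)C(C)C)C=C2OC)CO[Si](C)(C)C(C)(C)C)c(OC(=O)N(CC)CC)c1CC=C(C)C | intermediate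
30 | 2-[(2R)-2-Ar-3-(tert-butyldimethylsilyloxy)propyl]-6-(dimethoxymethyl)-3-methoxy-5-(triisopropylsilyloxy)phenol | COc1ccc([C@@H](Cc2c(O)c(C(OC)OC)c(O[Si](C(C)C)(C(C)C)C(C)C)cc2OC)CO[Si](C)(C)C(C)(C)C)c(OC(=O)N(CC)CC)c1CC=C(C)C | intermediate
31 | 4-[(2R)-2-Ar-3-hydroxypropyl]-2-(dimethoxymethyl)-5-methoxybenzene-1,3-diol | COc1ccc([C@@H](Cc2c(O)c(C(OC)OC)c(O)cc2OC)CO)c(OC(=O)N(CC)CC)c1CC=C(C)C | intermediate
32 | (3R)-3-Ar-8-(dimethoxymethyl)-5-methoxychroman-7-ol | COc1ccc([C@@H]2COc3c(C(OC)OC)c(O)cc(OC)c3C2)c(OC(=O)N(CC)CC)c1CC=C(C)C | intermediate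
33 | (3R)-8-(dimethoxymethyl)-3-[2-hydroxy-4-methoxy-3-(3-methylbut-2-en-1-yl)phenyl]-5-methoxychroman-7-ol (formed in situ) | COc1ccc([C@@H]2COc3c(C(OC)OC)c(O)cc(OC)c3C2)c(O)c1CC=C(C)C | intermediate
34 | (3R)-7-hydroxy-3-[2-hydroxy-4-methoxy-3-(3-methylbut-2-en-1-yl)phenyl]-5-methoxychroman-8-carbaldehyde | COc1ccc([C@@H]2COc3c(C=O)c(O)cc(OC)c3C2)c(O)c1CC=C(C)C | target

**Step count and risks**
Total step count: 15. Longest linear sequence: 13 steps (steps 1–8, 10, 12–15); steps 9 and 11 each make one small partner.

Steps most likely to fail: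

1. Step 12. Capture of vinylketene 26 by 25 may be slow, because the acetal is inductively withdrawing and branched at the very carbon that must bond to the ketene, and the propargylic acetal can ionise with loss of methoxide. The ketene would then dimerise or acylate the product phenol. The fallback sets out from 21 and comes back at 34; it carries the formyl carbon as a silyloxymethyl group, which is closest to the alkyl-substituted siloxyalkynes of the precedent. Commercial tert-butyldimethyl(prop-2-yn-1-yloxy)silane would be converted in one flask (n-BuLi; lithium tert-butyl peroxide; TIPSOTf) into 3-(tert-butyldimethylsilyloxy)-1-(triisopropylsilyloxy)prop-1-yne F1. Heating 21 with it under the conditions of step 12 should give the benzannulated phenol F2. TBAF should then give the tetraol F3, and MnO2 should oxidise only the benzylic alcohol to the salicylaldehyde F4. Mitsunobu closure as in step 14 should give the chroman aldehyde carbamate F5, and hydrolysis of the carbamate (NaOH, EtOH/H2O, reflux, argon) should give 34.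

2. Step 5. Enantioselectivity may erode if the ortho carbamate binds the silyl bromide or the catalyst and opens an uncatalysed background ring-opening. The fallback sets out from 9 and comes back at 11, replacing asymmetric catalysis by resolution. Opening with TMSBr alone (CH2Cl2, −20 °C) should give the racemic trimethylsilyl ether F6, and methanolysis the racemic bromohydrin F7. Kinetic resolution by lipase-catalysed acylation (immobilised Burkholderia cepacia lipase, vinyl acetate, t-BuOMe), with the enzyme selected so that the (S)-alcohol is acetylated, would remove it as the (S)-acetate F8 and leave (R)-11, at the cost of half the material.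

3. Step 15. The aluminium phenoxide at C7 can push methoxide out of the neighbouring acetal and the resulting quinone methide would be reduced (over-reduction at the C8 carbon); alternatively, hydride attack on the doubly ortho-flanked carbamate may stall at room temperature. The fallback sets out from 32 and comes back at 34, inverting the order and avoiding hydride. Mild hydrolysis of the acetal (PPTS, acetone/H2O, rt) should give the aldehyde carbamate F9 (the same compound as F5). The carbamate would then be cleaved by hydrolysis (NaOH, EtOH/H2O, reflux, argon), which the non-enolisable, phenoxide-deactivated aldehyde should tolerate.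

**Further compounds**
F1 | step 12 | 3-(tert-butyldimethylsilyloxy)-1-(triisopropylsilyloxy)prop-1-yne | CC(C)(C)[Si](C)(C)OCC#CO[Si](C(C)C)(C(C)C)C(C)C
F2 | step 12 | 2-[(2R)-2-Ar-3-(tert-butyldimethylsilyloxy)propyl]-6-[(tert-butyldimethylsilyloxy)methyl]-3-methoxy-5-(triisopropylsilyloxy)phenol | COc1ccc([C@@H](Cc2c(O)c(CO[Si](C)(C)C(C)(C)C)c(O[Si](C(C)C)(C(C)C)C(C)C)cc2OC)CO[Si](C)(C)C(C)(C)C)c(OC(=O)N(CC)CC)c1CC=C(C)C
F3 | step 12 | 4-[(2R)-2-Ar-3-hydroxypropyl]-2-(hydroxymethyl)-5-methoxybenzene-1,3-diol | COc1ccc([C@@H](Cc2c(O)c(CO)c(O)cc2OC)CO)c(OC(=O)N(CC)CC)c1CC=C(C)C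
F4 | step 12 | 3-[(2R)-2-Ar-3-hydroxypropyl]-2,6-dihydroxy-4-methoxybenzaldehyde | COc1ccc([C@@H](Cc2c(O)c(C=O)c(O)cc2OC)CO)c(OC(=O)N(CC)CC)c1CC=C(C)C
F5 | step 12 | (3R)-3-Ar-7-hydroxy-5-methoxychroman-8-carbaldehyde | COc1ccc([C@@H]2COc3c(C=O)c(O)cc(OC)c3C2)c(OC(=O)N(CC)CC)c1CC=C(C)C
F6 | step 5 | racemic (2-Ar-3-bromopropoxy)trimethylsilane | COc1ccc(C(CBr)CO[Si](C)(C)C)c(OC(=O)N(CC)CC)c1CC=C(C)C
F7 | step 5 | racemic 2-Ar-3-bromopropan-1-ol | COc1ccc(C(CBr)CO)c(OC(=O)N(CC)CC)c1CC=C(C)C
F8 | step 5 | (2S)-2-Ar-3-bromopropyl acetate | COc1ccc([C@H](CBr)COC(C)=O)c(OC(=O)N(CC)CC)c1CC=C(C)C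
F9 | step 15 | (3R)-3-Ar-7-hydroxy-5-methoxychroman-8-carbaldehyde | COc1ccc([C@@H]2COc3c(C=O)c(O)cc(OC)c3C2)c(OC(=O)N(CC)CC)c1CC=C(C)C
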